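**Strategy.** The oxolane ring (O1, C2 aryl, C3 hydroxymethyl, C4 aroyl, C5) holds a p-methoxyaryl donor on C2 and a carbonyl acceptor on C4. This 1,3-relationship marks C2–C3–C4 as a former donor–acceptor cyclopropane and O1–C5 as formaldehyde. One Lewis-acid formal [3+2] annulation therefore closes the ring, makes O1–C2 and C4–C5, and sets C2 trans to C3. The C3 configuration comes from an organocatalytic cyclopropanation and is the only source of chirality. The precursor is an enantiopure trans-2-aryl-3-(silyloxymethyl)cyclopropane-1,1-diester; the geminal diester is afterwards trimmed to the aryl ketone and C4 is set by equilibration.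

Key step: step 4

Remark on locants: O1, C2 (aryl), C3 (hydroxymethyl), C4 (aroyl), C5 are used in the prose, also for the cyclopropane carbons that become them; systematic names number the ring from the other side and carry their own locants.
Assumption: 1 (O-benzylisovanillin) and 2 are taken as catalogue compounds.
Remark on the precursor: the C3 hydroxymethyl group is carried as a TBDPS ether, not a TBS ether, because a primary TBS ether is at risk under metal triflates and in hot wet DMSO, and a freed alcohol would lactonise onto the cis ester.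

Step 1
Reactants: 1 3-(benzyloxy)-4-methoxybenzaldehyde; 2 (triphenylphosphoranylidene)acetaldehyde
Product: 3 (2E)-3-[3-(benzyloxy)-4-methoxyphenyl]prop-2-enal
Conditions: toluene, 80 °C
Reagents that add atoms: none
Why: Wittig olefination with the stabilised formylmethylene ylide should give the E enal directly, a slight excess of 1 keeping double homologation down.

Step 2
Reactants: 3 (2E)-3-[3-(benzyloxy)-4-methoxyphenyl]prop-2-enal; 4 dimethyl bromomalonate
Product: 6 dimethyl (2S,3R)-2-[3-(benzyloxy)-4-methoxyphenyl]-3-(hydroxymethyl)cyclopropane-1,1-dicarboxylate, via formylcyclopropane 5 (not isolated)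
Conditions: (S)-2-[diphenyl(trimethylsilyloxy)methyl]pyrrolidine (20 mol%), 2,6-lutidine, CH2Cl2, 0 °C; then MeOH, NaBH4, −20 °C; cold aq. NH4Cl
Reagents that add atoms: none
Why: In this Michael-initiated ring closure the bromomalonate adds to the face of the E-iminium ion not shielded by the diphenyl(silyloxy)methyl group, which sets the aryl-bearing carbon (S); the enamine then closes the cyclopropane by 3-exo-tet alkylation trans to the aryl group, which sets the formyl-bearing carbon (R, the future C3), and borohydride reduction in the same flask removes the labile aldehyde before isolation.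

Step 3
Reactants: 6 dimethyl (2S,3R)-2-[3-(benzyloxy)-4-methoxyphenyl]-3-(hydroxymethyl)cyclopropane-1,1-dicarboxylate
Product: 7 dimethyl (2S,3R)-2-[3-(benzyloxy)-4-methoxyphenyl]-3-{[tert-butyl(diphenyl)silyl]oxymethyl}cyclopropane-1,1-dicarboxylate
Conditions: TBDPSCl, imidazole, CH2Cl2, 0 °C to rt (crude 6 used at once)
Reagents that add atoms: tert-butyl(chloro)diphenylsilane, CC(C)(C)[Si](Cl)(c1ccccc1)c1ccccc1
Why: Imidazole-promoted silylation of the primary alcohol (silyl ether protection) is fast at low temperature and should outrun lactonisation onto the cis ester.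

Step 4
Reactants: 7 dimethyl (2S,3R)-2-[3-(benzyloxy)-4-methoxyphenyl]-3-{[tert-butyl(diphenyl)silyl]oxymethyl}cyclopropane-1,1-dicarboxylate; 8 formaldehyde (added as dry paraformaldehyde)
Product: 9 dimethyl (4R,5S)-5-[3-(benzyloxy)-4-methoxyphenyl]-4-{[tert-butyl(diphenyl)silyl]oxymethyl}oxolane-3,3-dicarboxylate
Conditions: (CH2O)n (3 equiv), Sn(OTf)2 (10 mol%), 4 Å MS, ClCH2CH2Cl, rt to 40 °C
Reagents that add atoms: none
Why: Proposed new method: Sn(OTf)2 bound to the geminal diester weakens the bond between the diester carbon and the aryl-bearing carbon, which, helped by the p-methoxy group, ionises to a benzylic cation/tin malonate ion pair; formaldehyde oxygen adds to the cation (O1–C2) and the malonate carbon then attacks the resulting O-alkylated oxocarbenium carbon (C4–C5). The closest known reaction is the Lewis-acid-catalysed formal [3+2] annulation of 2-arylcyclopropane-1,1-diesters with aldehydes; new are formaldehyde as the carbonyl partner and a 3-substituted cyclopropane in the same reaction. The oxolane, the only ring formed, closes through C–C bond formation in a formally 5-endo-trig attack on the oxocarbenium ion, the mode common to this family of annulations. C2 is the only new stereocentre and is controlled by the untouched C3 centre: capture and closure anti to the silyloxymethyl group give the 2,3-trans oxolane, and because the electron-rich 2-aryl C–O bond can reopen under the Lewis acid the mixture should converge on this more stable isomer even if an invertive opening first delivers some cis product. The step needs cleavage of the aryl-bearing and not the silyloxymethyl-bearing cyclopropane bond, which the alkoxyaryl donor secures, and trans selectivity at C2, which the C3 substituent and thermodynamic control secure, while enantiopurity is safe because C3 never ionises. Excess formaldehyde, molecular sieves and mild temperature are meant to hold back proton loss from the zwitterion to a styrene and capture of the cation by water.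

Step 5
Reactants: 9 dimethyl (4R,5S)-5-[3-(benzyloxy)-4-methoxyphenyl]-4-{[tert-butyl(diphenyl)silyl]oxymethyl}oxolane-3,3-dicarboxylate
Product: 10 methyl (4R,5S)-5-[3-(benzyloxy)-4-methoxyphenyl]-4-{[tert-butyl(diphenyl)silyl]oxymethyl}oxolane-3-carboxylate (both epimers at the ester-bearing carbon)
Conditions: LiCl, H2O, DMSO, 150 °C
Reagents that add atoms: none
Why: In the Krapcho dealkoxycarbonylation chloride demethylates one ester, the carboxylate loses CO2 and water protonates the enolate, under neutral conditions that should spare the silyl and benzyl ethers and the 2-aryl oxolane; the trans ester is expected to prevail, but the configuration at C4 is not relied on until step 9.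

Step 6
Reactants: 10 methyl (4R,5S)-5-[3-(benzyloxy)-4-methoxyphenyl]-4-{[tert-butyl(diphenyl)silyl]oxymethyl}oxolane-3-carboxylate
Product: 11 (4R,5S)-5-[3-(benzyloxy)-4-methoxyphenyl]-4-{[tert-butyl(diphenyl)silyl]oxymethyl}-N-methoxy-N-methyloxolane-3-carboxamide (both epimers at the amide-bearing carbon)
Conditions: MeNH(OMe)·HCl, iPrMgCl, THF, −20 to 0 °C
Reagents that add atoms: N,O-dimethylhydroxylamine hydrochloride, CNOC.Cl
Why: Aminolysis of the methyl ester by the chloromagnesium amide of N,O-dimethylhydroxylamine (direct ester-to-Weinreb-amide conversion) avoids acid, which the 2-aryl oxolane would not tolerate.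

Step 7
Reactants: 12 5-bromo-2-methoxyphenol
Product: 13 2-(benzyloxy)-4-bromo-1-methoxybenzene
Conditions: BnBr, K2CO3, DMF, rt
Reagents that add atoms: benzyl bromide, BrCc1ccccc1
Why: Williamson ether synthesis on the phenoxide is routine and gives the same protecting group as on the other aryl ring.

Step 8
Reactants: 11 (4R,5S)-5-[3-(benzyloxy)-4-methoxyphenyl]-4-{[tert-butyl(diphenyl)silyl]oxymethyl}-N-methoxy-N-methyloxolane-3-carboxamide; 13 2-(benzyloxy)-4-bromo-1-methoxybenzene
Product: 15 [3-(benzyloxy)-4-methoxyphenyl][(4R,5S)-5-[3-(benzyloxy)-4-methoxyphenyl]-4-{[tert-butyl(diphenyl)silyl]oxymethyl}oxolan-3-yl]methanone (both epimers at the aroyl-bearing carbon), via aryllithium 14 (not isolated)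
Conditions: 13, n-BuLi, THF, −78 °C; then 11, −78 °C; aq. NH4Cl
Reagents that add atoms: none
Why: Bromine–lithium exchange gives the aryllithium, which should add only once because the chelated tetrahedral adduct of the Weinreb amide holds until the quench (Weinreb ketone synthesis).

Step 9
Reactants: 15 [3-(benzyloxy)-4-methoxyphenyl][(4R,5S)-5-[3-(benzyloxy)-4-methoxyphenyl]-4-{[tert-butyl(diphenyl)silyl]oxymethyl}oxolan-3-yl]methanone
Product: 16 [3-(benzyloxy)-4-methoxyphenyl][(3S,4R,5S)-5-[3-(benzyloxy)-4-methoxyphenyl]-4-{[tert-butyl(diphenyl)silyl]oxymethyl}oxolan-3-yl]methanone (all-trans)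
Conditions: DBU, CH2Cl2, rt
Reagents that add atoms: none
Why: Base-mediated epimerisation through the ketone enolate should funnel both C4 epimers into the isomer with the aroyl group trans to the C3 substituent, so C4 (S) is set under thermodynamic control; β-elimination of O1 is not expected because the C5–O1 bond lies near the nodal plane of the exocyclic enolate (the reverse of a 5-endo-trig closure).

Step 10
Reactants: 16 [3-(benzyloxy)-4-methoxyphenyl][(3S,4R,5S)-5-[3-(benzyloxy)-4-methoxyphenyl]-4-{[tert-butyl(diphenyl)silyl]oxymethyl}oxolan-3-yl]methanone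
Product: 17 [3-(benzyloxy)-4-methoxyphenyl][(3S,4R,5S)-5-[3-(benzyloxy)-4-methoxyphenyl]-4-(hydroxymethyl)oxolan-3-yl]methanone
Conditions: TBAF, AcOH, THF, 0 °C to rt
Reagents that add atoms: none
Why: Fluoride-mediated desilylation is buffered with acetic acid so that C4 is not epimerised again once the free alcohol could hold a cis isomer as a bicyclic hemiketal.

Step 11
Reactants: 17 [3-(benzyloxy)-4-methoxyphenyl][(3S,4R,5S)-5-[3-(benzyloxy)-4-methoxyphenyl]-4-(hydroxymethyl)oxolan-3-yl]methanone
Product: 18 (3-hydroxy-4-methoxyphenyl)[(3S,4R,5S)-4-(hydroxymethyl)-5-(3-hydroxy-4-methoxyphenyl)oxolan-3-yl]methanone (CNP0234761.1)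
Conditions: H2 (1 atm), Pd/C, EtOAc, rt
Reagents that add atoms: none
Why: Catalytic hydrogenolysis of the two aryl benzyl ethers under neutral conditions should be much faster than reduction of the electron-rich aryl ketone or cleavage of the cyclic benzylic ether.

**Compound list**

1 | 3-(benzyloxy)-4-methoxybenzaldehyde | COc1ccc(C=O)cc1OCc1ccccc1 | starting material
2 | (triphenylphosphoranylidene)acetaldehyde | O=CC=P(c1ccccc1)(c1ccccc1)c1ccccc1 | starting material
3 | (2E)-3-[3-(benzyloxy)-4-methoxyphenyl]prop-2-enal | COc1ccc(/C=C/C=O)cc1OCc1ccccc1 | intermediate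
4 | dimethyl bromomalonate | COC(=O)C(Br)C(=O)OC | starting material
5 | dimethyl (2S,3R)-2-[3-(benzyloxy)-4-methoxyphenyl]-3-formylcyclopropane-1,1-dicarboxylate (trans; not isolated) | COc1ccc([C@@H]2[C@@H](C=O)C2(C(=O)OC)C(=O)OC)cc1OCc1ccccc1 | intermediate
6 | dimethyl (2S,3R)-2-[3-(benzyloxy)-4-methoxyphenyl]-3-(hydroxymethyl)cyclopropane-1,1-dicarboxylate | COc1ccc([C@@H]2[C@@H](CO)C2(C(=O)OC)C(=O)OC)cc1OCc1ccccc1 | intermediate
7 | dimethyl (2S,3R)-2-[3-(benzyloxy)-4-methoxyphenyl]-3-{[tert-butyl(diphenyl)silyl]oxymethyl}cyclopropane-1,1-dicarboxylate (trans) | COc1ccc([C@@H]2[C@@H](CO[Si](c3ccccc3)(c3ccccc3)C(C)(C)C)C2(C(=O)OC)C(=O)OC)cc1OCc1ccccc1 | intermediate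
8 | formaldehyde (used as paraformaldehyde) | C=O | starting material
9 | dimethyl (4R,5S)-5-[3-(benzyloxy)-4-methoxyphenyl]-4-{[tert-butyl(diphenyl)silyl]oxymethyl}oxolane-3,3-dicarboxylate (4,5-trans) | COC(=O)C1(C(=O)OC)CO[C@H](c2ccc(OC)c(OCc3ccccc3)c2)[C@H]1CO[Si](c2ccccc2)(c2ccccc2)C(C)(C)C | intermediate
10 | methyl (4R,5S)-5-[3-(benzyloxy)-4-methoxyphenyl]-4-{[tert-butyl(diphenyl)silyl]oxymethyl}oxolane-3-carboxylate (both epimers at the ester-bearing carbon, which is left open in the SMILES) | COC(=O)C1CO[C@H](c2ccc(OC)c(OCc3ccccc3)c2)[C@H]1CO[Si](c2ccccc2)(c2ccccc2)C(C)(C)C | intermediate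
11 | (4R,5S)-5-[3-(benzyloxy)-4-methoxyphenyl]-4-{[tert-butyl(diphenyl)silyl]oxymethyl}-N-methoxy-N-methyloxolane-3-carboxamide (both epimers at the amide-bearing carbon) | CON(C)C(=O)C1CO[C@H](c2ccc(OC)c(OCc3ccccc3)c2)[C@H]1CO[Si](c2ccccc2)(c2ccccc2)C(C)(C)C | intermediate
12 | 5-bromo-2-methoxyphenol | COc1ccc(Br)cc1O | starting material
13 | 2-(benzyloxy)-4-bromo-1-methoxybenzene | COc1ccc(Br)cc1OCc1ccccc1 | intermediate
14 | [3-(benzyloxy)-4-methoxyphenyl]lithium (not isolated) | [Li]c1ccc(OC)c(OCc2ccccc2)c1 | intermediate
15 | [3-(benzyloxy)-4-methoxyphenyl][(4R,5S)-5-[3-(benzyloxy)-4-methoxyphenyl]-4-{[tert-butyl(diphenyl)silyl]oxymethyl}oxolan-3-yl]methanone (both epimers at the aroyl-bearing carbon) | COc1ccc(C(=O)C2CO[C@H](c3ccc(OC)c(OCc4ccccc4)c3)[C@H]2CO[Si](c3ccccc3)(c3ccccc3)C(C)(C)C)cc1OCc1ccccc1 | intermediate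
16 | [3-(benzyloxy)-4-methoxyphenyl][(3S,4R,5S)-5-[3-(benzyloxy)-4-methoxyphenyl]-4-{[tert-butyl(diphenyl)silyl]oxymethyl}oxolan-3-yl]methanone (all-trans) | COc1ccc(C(=O)[C@@H]2CO[C@H](c3ccc(OC)c(OCc4ccccc4)c3)[C@H]2CO[Si](c3ccccc3)(c3ccccc3)C(C)(C)C)cc1OCc1ccccc1 | intermediate
17 | [3-(benzyloxy)-4-methoxyphenyl][(3S,4R,5S)-5-[3-(benzyloxy)-4-methoxyphenyl]-4-(hydroxymethyl)oxolan-3-yl]methanone | COc1ccc(C(=O)[C@@H]2CO[C@H](c3ccc(OC)c(OCc4ccccc4)c3)[C@H]2CO)cc1OCc1ccccc1 | intermediate
18 | (3-hydroxy-4-methoxyphenyl)[(3S,4R,5S)-4-(hydroxymethyl)-5-(3-hydroxy-4-methoxyphenyl)oxolan-3-yl]methanone | COc1ccc(C(=O)[C@@H]2CO[C@H](c3ccc(OC)c(O)c3)[C@H]2CO)cc1O | target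

**Step count.** Total: 11 steps. Longest linear sequence: 10 steps (steps 1–6 and 8–11, from 1 to 18); step 7 is a one-step side branch.

**Steps most likely to fail**

Step 4 (proposed new method). The ion pair may collapse by proton loss from C3 to a styrene, the cation may be intercepted by water or formaldehyde oligomers, or an invertive opening may leave the 2,3-cis oxolane without later equilibration. The fallback uses known reactions, sets out from 7 and comes back at 9. Lewis-acid-catalysed ring opening of the cyclopropane by methanol (Cu(OTf)2 cat., MeOH/CH2Cl2, rt) should give the γ-methoxy malonate dimethyl 2-[(2R)-1-[3-(benzyloxy)-4-methoxyphenyl]-3-{[tert-butyl(diphenyl)silyl]oxy}-1-methoxypropan-2-yl]propanedioate F1 as benzylic epimers. Base-catalysed hydroxymethylation of its malonate CH (aq. CH2O, K2CO3 cat., THF, rt) gives dimethyl 2-[(2R)-1-[3-(benzyloxy)-4-methoxyphenyl]-3-{[tert-butyl(diphenyl)silyl]oxy}-1-methoxypropan-2-yl]-2-(hydroxymethyl)propanedioate F2. Acid-catalysed etherification (BF3·OEt2 cat., CH2Cl2, 0 °C) then ionises the p-methoxybenzylic methyl ether, and the primary alcohol closes the ring trans to the C3 substituent under thermodynamic control, which gives 9.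

Step 2. Conjugate addition to the electron-rich iminium ion may be slow, and the amine may reopen the p-alkoxyaryl formylcyclopropane through its enamine, with erosion of enantiopurity and trans selectivity. The fallback sets out from 3 and comes back at 5, which is reduced to 6 as before. Michael addition of dimethyl malonate to 3 with the same (S)-prolinol silyl ether in EtOH, a robust reaction for aryl enals, gives dimethyl 2-[(1R)-1-[3-(benzyloxy)-4-methoxyphenyl]-3-oxopropyl]propanedioate F3. Oxidative ring closure in the absence of the amine (I2, DBU, CH2Cl2, 0 °C) proceeds by iodination of the malonate carbon and 3-exo-tet alkylation of the aldehyde enolate, and gives the trans formylcyclopropane 5.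

Step 5. Demethylation at the congested quaternary malonate may be slow, and long heating may cost the silyl ether, followed by lactonisation. The fallback sets out from 9 and comes back at 10. Mono-saponification (LiOH, THF/MeOH/H2O, rt; then acidification) gives the malonic half-ester (4R,5S)-5-[3-(benzyloxy)-4-methoxyphenyl]-4-{[tert-butyl(diphenyl)silyl]oxymethyl}-3-(methoxycarbonyl)oxolane-3-carboxylic acid F4. Thermal decarboxylation (toluene, Et3N cat., 110 °C) converts it into 10 at a far lower temperature than the chloride-mediated process.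

**Further compounds**

F1 | step 4 | dimethyl 2-[(2R)-1-[3-(benzyloxy)-4-methoxyphenyl]-3-{[tert-butyl(diphenyl)silyl]oxy}-1-methoxypropan-2-yl]propanedioate (benzylic epimers) | COc1ccc(C(OC)[C@@H](CO[Si](c2ccccc2)(c2ccccc2)C(C)(C)C)C(C(=O)OC)C(=O)OC)cc1OCc1ccccc1
F2 | step 4 | dimethyl 2-[(2R)-1-[3-(benzyloxy)-4-methoxyphenyl]-3-{[tert-butyl(diphenyl)silyl]oxy}-1-methoxypropan-2-yl]-2-(hydroxymethyl)propanedioate (benzylic epimers) | COc1ccc(C(OC)[C@@H](CO[Si](c2ccccc2)(c2ccccc2)C(C)(C)C)C(CO)(C(=O)OC)C(=O)OC)cc1OCc1ccccc1
F3 | step 2 | dimethyl 2-[(1R)-1-[3-(benzyloxy)-4-methoxyphenyl]-3-oxopropyl]propanedioate | COc1ccc([C@@H](C(C(=O)OC)C(=O)OC)CC=O)cc1OCc1ccccc1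
F4 | step 5 | (4R,5S)-5-[3-(benzyloxy)-4-methoxyphenyl]-4-{[tert-butyl(diphenyl)silyl]oxymethyl}-3-(methoxycarbonyl)oxolane-3-carboxylic acid (configuration at the acid-bearing carbon left open) | COC(=O)C1(C(=O)O)CO[C@H](c2ccc(OC)c(OCc3ccccc3)c2)[C@H]1CO[Si](c2ccccc2)(c2ccccc2)C(C)(C)C
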